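## Retrosynthetic overview

1. Target 45 comes from nitrile 43 (the nitrile is the masked enal), and the E-alkene next to ring A comes from a Julia–Kocienski union of ring A sulfone 12 (fragment A) with ring B enal 40 (fragment B).
2. Fragment B: enal side chain by allylation, hydroboration and Wittig; Z-cyanoethylidene by Horner–Wadsworth–Emmons on the ring B ketone; tertiary carbinol by MeMgBr; quaternary centre by β-keto ester allylation; hydroxypropyl-bearing CH by cuprate addition.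
3. Ring B is closed by an intramolecular aldol (Knoevenagel) condensation of keto ester aldehyde 21, built from methyl acetoacetate dianion and (S)-benzyl glycidyl ether.
4. Fragment A: ring A is closed by an intramolecular aldol condensation of (2R)-2-methyl-5-oxohexanal (organocatalytic Michael adduct of propanal and methyl vinyl ketone), then two conjugate methylations, hydroxymethylation, thioether formation, methylenation and oxidation.
5. Ring order: ring A (step 2) and ring B (step 14) are made in separate branches and joined in step 26.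

Assumption: numbered compounds are substrates and carbon building blocks; simple reagents appear under Conditions.

## Fragment A (ring A sulfone)

Step 1
Reactants: 1 propanal; 2 but-3-en-2-one (methyl vinyl ketone)
Product: 3 (2R)-2-methyl-5-oxohexanal
Conditions: (S)-2-[methoxy(diphenyl)methyl]pyrrolidine (5 mol %), ethyl 3,4-dihydroxybenzoate (20 mol %), neat, 4 °C
Reagents that add atoms: none
Why: Enamine-catalysed asymmetric Michael addition in which the (E)-enamine of propanal attacks the enone from the face not shielded by the methoxy(diphenyl)methyl group, which sets the 2R centre (later the methyl-bearing stereocentre of ring A).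

Step 2
Reactants: 3 (2R)-2-methyl-5-oxohexanal
Product: 5 (4R)-4-methylcyclohex-2-en-1-one, via aldol adduct 4 (not isolated)
Conditions: LiOH (20 mol %), i-PrOH, rt
Reagents that add atoms: none
Why: Intramolecular aldol condensation (methyl ketone enolate onto the aldehyde, then base-induced β-elimination of water) closes ring A, and cyclisation outpaces enolisation of the aldehyde so the methyl-bearing centre is kept.

Step 3
Reactants: 5 (4R)-4-methylcyclohex-2-en-1-one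
Product: 6 trimethyl{[(3S,4R)-3,4-dimethylcyclohex-1-en-1-yl]oxy}silane
Conditions: MeMgBr, CuBr·SMe2 (5 mol %), Me3SiCl, HMPA, THF, −78 °C
Reagents that add atoms: methylmagnesium bromide, C[Mg]Br; chlorotrimethylsilane, C[Si](C)(C)Cl
Why: Copper-catalysed conjugate addition with in situ silyl trapping gives the regiodefined silyl enol ether, the methyl entering trans to the existing methyl (this new centre is removed again in step 4).

Step 4
Reactants: 6 trimethyl{[(3S,4R)-3,4-dimethylcyclohex-1-en-1-yl]oxy}silane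
Product: 7 (4R)-3,4-dimethylcyclohex-2-en-1-one
Conditions: Pd(OAc)2 (10 mol %), O2 (1 atm), DMSO, rt
Reagents that add atoms: none
Why: Saegusa–Ito oxidation, in which the palladium enolate formed from the silyl enol ether undergoes β-hydride elimination toward C-3 only, so the enone returns one methyl richer with C-4 untouched.

Step 5
Reactants: 7 (4R)-3,4-dimethylcyclohex-2-en-1-one
Product: 8 trimethyl{[(4R)-3,3,4-trimethylcyclohex-1-en-1-yl]oxy}silane
Conditions: MeMgBr, CuBr·SMe2 (10 mol %), Me3SiCl, HMPA, THF, −78 → −40 °C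
Reagents that add atoms: methylmagnesium bromide, C[Mg]Br; chlorotrimethylsilane, C[Si](C)(C)Cl
Why: A second copper-catalysed conjugate methylation, accelerated by Me3SiCl and HMPA, builds the gem-dimethyl carbon of ring A and stores the enolate regiospecifically next to it.

Step 6
Reactants: 8 trimethyl{[(4R)-3,3,4-trimethylcyclohex-1-en-1-yl]oxy}silane
Product: 9 (4R)-2-(hydroxymethyl)-3,3,4-trimethylcyclohexan-1-one
Conditions: aq. HCHO, Yb(OTf)3 (10 mol %), THF, rt
Reagents that add atoms: formaldehyde, C=O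
Why: Lewis-acid-catalysed Mukaiyama aldol (hydroxymethylation) puts the one-carbon unit only on the enol ether carbon; the new α-centre forms as a mixture that is equilibrated in step 7.

Step 7
Reactants: 9 (4R)-2-(hydroxymethyl)-3,3,4-trimethylcyclohexan-1-one
Product: 10 (2R,4R)-3,3,4-trimethyl-2-{[(1-phenyl-1H-tetrazol-5-yl)sulfanyl]methyl}cyclohexan-1-one
Conditions: 1-phenyl-1H-tetrazole-5-thiol, PPh3, DIAD, THF, 0 °C → rt; then DBU (10 mol %), CH2Cl2, rt
Reagents that add atoms: 1-phenyl-1H-tetrazole-5-thiol, Sc1nnnn1-c1ccccc1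
Why: Mitsunobu thioetherification (elimination to the enone and thia-Michael addition would give the same product), after which base equilibration of the ketone α-centre gives the thermodynamically preferred 2,4-cis isomer with both substituents equatorial, setting the chain-bearing ring carbon relative to the methyl-bearing one.

Step 8
Reactants: 10 (2R,4R)-3,3,4-trimethyl-2-{[(1-phenyl-1H-tetrazol-5-yl)sulfanyl]methyl}cyclohexan-1-one
Product: 11 1-phenyl-5-({[(1S,3R)-2,2,3-trimethyl-6-methylidenecyclohexyl]methyl}sulfanyl)-1H-tetrazole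
Conditions: Zn, CH2Br2, TiCl4, THF/CH2Cl2, 0 °C → rt
Reagents that add atoms: dibromomethane, BrCBr
Why: Takai–Lombardo methylenation is non-basic, so the hindered β-thio ketone becomes the exocyclic alkene without epimerisation at the α-carbon or loss of thiolate.

Step 9
Reactants: 11 1-phenyl-5-({[(1S,3R)-2,2,3-trimethyl-6-methylidenecyclohexyl]methyl}sulfanyl)-1H-tetrazole
Product: 12 1-phenyl-5-({[(1S,3R)-2,2,3-trimethyl-6-methylidenecyclohexyl]methyl}sulfonyl)-1H-tetrazole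
Conditions: (NH4)6Mo7O24·4H2O (10 mol %), H2O2 (30 % aq.), EtOH, 0 °C → rt
Reagents that add atoms: hydrogen peroxide, OO
Why: Molybdate-catalysed sulfide oxidation goes cleanly to the sulfone and leaves the unactivated 1,1-disubstituted alkene alone.

## Fragment B (ring B enal)

Step 10
Reactants: 13 3-bromopropan-1-ol
Product: 14 (3-bromopropoxy)(tert-butyl)diphenylsilane
Conditions: t-BuPh2SiCl, imidazole, CH2Cl2, 0 °C → rt
Reagents that add atoms: tert-butyl(chloro)diphenylsilane, CC(C)(C)[Si](Cl)(c1ccccc1)c1ccccc1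
Why: Routine silyl ether formation on a primary alcohol.

Step 11
Reactants: 15 methyl 3-oxobutanoate (methyl acetoacetate); 16 (2S)-2-[(benzyloxy)methyl]oxirane
Product: 18 methyl (6S)-7-(benzyloxy)-6-hydroxy-3-oxoheptanoate, via dianion 17 (not isolated)
Conditions: NaH, THF, 0 °C; n-BuLi, 0 °C; then 16, −20 °C → rt
Reagents that add atoms: none
Why: Weiler dianion alkylation in which the terminal carbanion opens the epoxide at its unsubstituted carbon by backside attack, so the carbinol centre of 16 (the control element for ring B) is carried over unchanged.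

Step 12
Reactants: 18 methyl (6S)-7-(benzyloxy)-6-hydroxy-3-oxoheptanoate
Product: 19 methyl (6S)-7-(benzyloxy)-3-oxo-6-[(triethylsilyl)oxy]heptanoate
Conditions: Et3SiCl, imidazole, DMF, 0 °C
Reagents that add atoms: chlorotriethylsilane, CC[Si](Cl)(CC)CC
Why: Silylation of the secondary alcohol (reached through the open hydroxy ketone form) blocks hemiketal formation and provides the group that will steer the cuprate addition.

Step 13
Reactants: 19 methyl (6S)-7-(benzyloxy)-3-oxo-6-[(triethylsilyl)oxy]heptanoate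
Product: 20 methyl (6S)-7-hydroxy-3-oxo-6-[(triethylsilyl)oxy]heptanoate
Conditions: H2 (1 atm), Pd/C (10 %), EtOAc, rt
Reagents that add atoms: none
Why: Hydrogenolysis removes the benzyl ether without affecting the β-keto ester or the silyl ether in a non-protic solvent.

Step 14
Reactants: 20 methyl (6S)-7-hydroxy-3-oxo-6-[(triethylsilyl)oxy]heptanoate
Product: 23 methyl (3S)-6-oxo-3-[(triethylsilyl)oxy]cyclohex-1-ene-1-carboxylate, via aldehyde 21 (not isolated), via aldol adduct 22 (not isolated)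
Conditions: Dess–Martin periodinane, CH2Cl2, 0 °C → rt; then piperidine (0.3 equiv), 4 Å molecular sieves, 0 °C
Reagents that add atoms: none
Why: Oxidation gives the α-silyloxy aldehyde, whose β-keto ester carbon (the future quaternary carbon) adds to the aldehyde carbon (the future side-chain CH) in an amine-catalysed intramolecular aldol (Knoevenagel) condensation that closes ring B; the silyloxy centre is not involved and is kept under the cold, weakly basic conditions.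

Step 15
Reactants: 23 methyl (3S)-6-oxo-3-[(triethylsilyl)oxy]cyclohex-1-ene-1-carboxylate; 14 (3-bromopropoxy)(tert-butyl)diphenylsilane
Product: 25 methyl (2S,3S)-2-{3-[(tert-butyldiphenylsilyl)oxy]propyl}-6-oxo-3-[(triethylsilyl)oxy]cyclohexane-1-carboxylate, via Grignard reagent 24 (not isolated)
Conditions: 14, Mg, THF, rt; CuBr·SMe2 (20 mol %), THF, −78 °C; then 23, −78 → −40 °C
Reagents that add atoms: none
Why: Copper-catalysed conjugate addition to the doubly activated enone occurs anti to the neighbouring silyloxy group, which sets the side-chain CH with the chain trans to OSiEt3.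

Step 16
Reactants: 25 methyl (2S,3S)-2-{3-[(tert-butyldiphenylsilyl)oxy]propyl}-6-oxo-3-[(triethylsilyl)oxy]cyclohexane-1-carboxylate; 26 3-bromoprop-1-ene (allyl bromide)
Product: 27 methyl (1R,2S,3S)-2-{3-[(tert-butyldiphenylsilyl)oxy]propyl}-6-oxo-1-(prop-2-en-1-yl)-3-[(triethylsilyl)oxy]cyclohexane-1-carboxylate
Conditions: K2CO3, acetone, 40 °C
Reagents that add atoms: none
Why: Enolate C-alkylation of the β-keto ester, with allyl bromide approaching anti to the adjacent side chain, sets the quaternary centre with the ester cis to that chain.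

Step 17
Reactants: 27 methyl (1R,2S,3S)-2-{3-[(tert-butyldiphenylsilyl)oxy]propyl}-6-oxo-1-(prop-2-en-1-yl)-3-[(triethylsilyl)oxy]cyclohexane-1-carboxylate
Product: 28 methyl (1R,2S,3S,6S)-2-{3-[(tert-butyldiphenylsilyl)oxy]propyl}-6-hydroxy-6-methyl-1-(prop-2-en-1-yl)-3-[(triethylsilyl)oxy]cyclohexane-1-carboxylate
Conditions: MeMgBr, CeCl3, THF, −78 °C
Reagents that add atoms: methylmagnesium bromide, C[Mg]Br
Why: Cerium-mediated Grignard 1,2-addition to the ketone only; in the chair that keeps the three large groups equatorial the ester is axial, so methyl adds from the opposite face and sets the tertiary carbinol with OH cis to the ester.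

Step 18
Reactants: 28 methyl (1R,2S,3S,6S)-2-{3-[(tert-butyldiphenylsilyl)oxy]propyl}-6-hydroxy-6-methyl-1-(prop-2-en-1-yl)-3-[(triethylsilyl)oxy]cyclohexane-1-carboxylate
Product: 29 (1S,2S,3S,4S)-3-{3-[(tert-butyldiphenylsilyl)oxy]propyl}-2-(hydroxymethyl)-1-methyl-2-(prop-2-en-1-yl)-4-[(triethylsilyl)oxy]cyclohexan-1-ol
Conditions: LiAlH4, THF, 0 °C
Reagents that add atoms: none
Why: Hydride reduction of the ester to the primary alcohol, which also removes the β-hydroxy ester and with it any retro-aldol pathway.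

Step 19
Reactants: 29 (1S,2S,3S,4S)-3-{3-[(tert-butyldiphenylsilyl)oxy]propyl}-2-(hydroxymethyl)-1-methyl-2-(prop-2-en-1-yl)-4-[(triethylsilyl)oxy]cyclohexan-1-ol
Product: 30 (4aS,5S,6S,8aS)-2,2-di-tert-butyl-5-{3-[(tert-butyldiphenylsilyl)oxy]propyl}-8a-methyl-4a-(prop-2-en-1-yl)-6-[(triethylsilyl)oxy]hexahydro-4H-benzo[d][1,3,2]dioxasiline
Conditions: t-Bu2Si(OTf)2, 2,6-lutidine, CH2Cl2, 0 °C
Reagents that add atoms: di-tert-butylsilyl bis(trifluoromethanesulfonate), CC(C)(C)[Si](OS(=O)(=O)C(F)(F)F)(OS(=O)(=O)C(F)(F)F)C(C)(C)C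
Why: Silylene acetal formation ties the cis primary and tertiary hydroxyls of the 1,3-diol into one six-membered ring that is stable to the base and oxidants used later.

Step 20
Reactants: 30 (4aS,5S,6S,8aS)-2,2-di-tert-butyl-5-{3-[(tert-butyldiphenylsilyl)oxy]propyl}-8a-methyl-4a-(prop-2-en-1-yl)-6-[(triethylsilyl)oxy]hexahydro-4H-benzo[d][1,3,2]dioxasiline
Product: 31 (4aS,5S,6S,8aS)-2,2-di-tert-butyl-5-{3-[(tert-butyldiphenylsilyl)oxy]propyl}-8a-methyl-4a-(prop-2-en-1-yl)hexahydro-4H-benzo[d][1,3,2]dioxasilin-6-ol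
Conditions: PPTS (10 mol %), MeOH/CH2Cl2, 0 °C → rt
Reagents that add atoms: none
Why: Acid-catalysed methanolysis removes the triethylsilyl ether far faster than the tert-butyldiphenylsilyl ether or the silylene acetal.

Step 21
Reactants: 31 (4aS,5S,6S,8aS)-2,2-di-tert-butyl-5-{3-[(tert-butyldiphenylsilyl)oxy]propyl}-8a-methyl-4a-(prop-2-en-1-yl)hexahydro-4H-benzo[d][1,3,2]dioxasilin-6-ol
Product: 32 (4aS,5S,8aS)-2,2-di-tert-butyl-5-{3-[(tert-butyldiphenylsilyl)oxy]propyl}-8a-methyl-4a-(prop-2-en-1-yl)tetrahydro-4H-benzo[d][1,3,2]dioxasilin-6(5H)-one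
Conditions: Dess–Martin periodinane, CH2Cl2, rt
Reagents that add atoms: none
Why: Mild neutral oxidation of the secondary alcohol gives the ring B ketone without epimerising the adjacent side-chain CH.

Step 22
Reactants: 32 (4aS,5S,8aS)-2,2-di-tert-butyl-5-{3-[(tert-butyldiphenylsilyl)oxy]propyl}-8a-methyl-4a-(prop-2-en-1-yl)tetrahydro-4H-benzo[d][1,3,2]dioxasilin-6(5H)-one; 33 diethyl (1-cyanoethyl)phosphonate
Product: 35 (2Z)-2-[(4aS,5R,8aS)-2,2-di-tert-butyl-5-{3-[(tert-butyldiphenylsilyl)oxy]propyl}-8a-methyl-4a-(prop-2-en-1-yl)tetrahydro-4H-benzo[d][1,3,2]dioxasilin-6(5H)-ylidene]propanenitrile, via sodium phosphonate 34 (not isolated)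
Conditions: 33, NaH, THF, 0 °C; then 32, 0 → 65 °C
Reagents that add atoms: none
Why: Horner–Wadsworth–Emmons olefination with a reactive α-cyano phosphonate; in the oxaphosphetane the methyl group avoids the branched side of the ketone, so the small linear nitrile should end syn to the side-chain CH (Z), which is also the less strained alkene.

Step 23
Reactants: 35 (2Z)-2-[(4aS,5R,8aS)-2,2-di-tert-butyl-5-{3-[(tert-butyldiphenylsilyl)oxy]propyl}-8a-methyl-4a-(prop-2-en-1-yl)tetrahydro-4H-benzo[d][1,3,2]dioxasilin-6(5H)-ylidene]propanenitrile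
Product: 37 (2Z)-2-[(4aS,5R,8aS)-2,2-di-tert-butyl-5-{3-[(tert-butyldiphenylsilyl)oxy]propyl}-4a-(3-hydroxypropyl)-8a-methyltetrahydro-4H-benzo[d][1,3,2]dioxasilin-6(5H)-ylidene]propanenitrile, via alkylborane 36 (not isolated)
Conditions: 9-BBN-H, THF, 0 °C → rt; then H2O2 (30 % aq.), NaOAc, 0 °C → rt
Reagents that add atoms: hydrogen peroxide, OO
Why: Anti-Markovnikov hydroboration–oxidation of the terminal alkene; the tetrasubstituted conjugated alkene and the nitrile do not react with 9-BBN-H.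

Step 24
Reactants: 37 (2Z)-2-[(4aS,5R,8aS)-2,2-di-tert-butyl-5-{3-[(tert-butyldiphenylsilyl)oxy]propyl}-4a-(3-hydroxypropyl)-8a-methyltetrahydro-4H-benzo[d][1,3,2]dioxasilin-6(5H)-ylidene]propanenitrile
Product: 38 (2Z)-2-[(4aS,5R,8aS)-2,2-di-tert-butyl-5-{3-[(tert-butyldiphenylsilyl)oxy]propyl}-8a-methyl-4a-(3-oxopropyl)tetrahydro-4H-benzo[d][1,3,2]dioxasilin-6(5H)-ylidene]propanenitrile
Conditions: Dess–Martin periodinane, CH2Cl2, rt
Reagents that add atoms: none
Why: Oxidation of the primary alcohol to the aldehyde; no free hydroxyl is left that could form a lactol.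

Step 25
Reactants: 38 (2Z)-2-[(4aS,5R,8aS)-2,2-di-tert-butyl-5-{3-[(tert-butyldiphenylsilyl)oxy]propyl}-8a-methyl-4a-(3-oxopropyl)tetrahydro-4H-benzo[d][1,3,2]dioxasilin-6(5H)-ylidene]propanenitrile; 39 2-(triphenyl-λ5-phosphanylidene)propanal
Product: 40 (2Z)-2-[(4aS,5R,8aS)-2,2-di-tert-butyl-5-{3-[(tert-butyldiphenylsilyl)oxy]propyl}-8a-methyl-4a-[(3E)-4-methyl-5-oxopent-3-en-1-yl]tetrahydro-4H-benzo[d][1,3,2]dioxasilin-6(5H)-ylidene]propanenitrile
Conditions: toluene, 90 °C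
Reagents that add atoms: none
Why: Wittig reaction of a stabilised ylide gives the (E)-2-methyl enal under thermodynamic control of the betaine stage.

## Coupling and end game

Step 26
Reactants: 12 1-phenyl-5-({[(1S,3R)-2,2,3-trimethyl-6-methylidenecyclohexyl]methyl}sulfonyl)-1H-tetrazole; 40 (2Z)-2-[(4aS,5R,8aS)-2,2-di-tert-butyl-5-{3-[(tert-butyldiphenylsilyl)oxy]propyl}-8a-methyl-4a-[(3E)-4-methyl-5-oxopent-3-en-1-yl]tetrahydro-4H-benzo[d][1,3,2]dioxasilin-6(5H)-ylidene]propanenitrile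
Product: 42 (2Z)-2-[(4aS,5R,8aS)-2,2-di-tert-butyl-5-{3-[(tert-butyldiphenylsilyl)oxy]propyl}-8a-methyl-4a-{(3E,5E)-4-methyl-6-[(1S,3R)-2,2,3-trimethyl-6-methylidenecyclohexyl]hexa-3,5-dien-1-yl}tetrahydro-4H-benzo[d][1,3,2]dioxasilin-6(5H)-ylidene]propanenitrile, via potassium sulfone carbanion 41 (not isolated)
Conditions: 12, KN(SiMe3)2, DME, −60 °C; then 40, −60 °C → rt
Reagents that add atoms: none
Why: Julia–Kocienski olefination (addition, Smiles rearrangement, loss of sulfur dioxide and tetrazololate) gives the E-disubstituted alkene with a potassium base in DME and leaves the allylic stereocentre of ring A untouched.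

Step 27
Reactants: 42 (2Z)-2-[(4aS,5R,8aS)-2,2-di-tert-butyl-5-{3-[(tert-butyldiphenylsilyl)oxy]propyl}-8a-methyl-4a-{(3E,5E)-4-methyl-6-[(1S,3R)-2,2,3-trimethyl-6-methylidenecyclohexyl]hexa-3,5-dien-1-yl}tetrahydro-4H-benzo[d][1,3,2]dioxasilin-6(5H)-ylidene]propanenitrile
Product: 43 (2Z)-2-[(2R,3S,4S)-4-hydroxy-3-(hydroxymethyl)-2-(3-hydroxypropyl)-4-methyl-3-{(3E,5E)-4-methyl-6-[(1S,3R)-2,2,3-trimethyl-6-methylidenecyclohexyl]hexa-3,5-dien-1-yl}cyclohexylidene]propanenitrile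
Conditions: n-Bu4NF, THF, rt
Reagents that add atoms: none
Why: Fluoride cleaves the silyl ether and the silylene acetal at the nitrile stage, where the molecule is not base-sensitive.

Step 28
Reactants: 43 (2Z)-2-[(2R,3S,4S)-4-hydroxy-3-(hydroxymethyl)-2-(3-hydroxypropyl)-4-methyl-3-{(3E,5E)-4-methyl-6-[(1S,3R)-2,2,3-trimethyl-6-methylidenecyclohexyl]hexa-3,5-dien-1-yl}cyclohexylidene]propanenitrile
Product: 45 (2Z)-2-[(2R,3S,4S)-4-hydroxy-3-(hydroxymethyl)-2-(3-hydroxypropyl)-4-methyl-3-{(3E,5E)-4-methyl-6-[(1S,3R)-2,2,3-trimethyl-6-methylidenecyclohexyl]hexa-3,5-dien-1-yl}cyclohexylidene]propanal, via aldimine 44 (not isolated)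
Conditions: i-Bu2AlH (7 equiv), CH2Cl2, −78 → −30 °C; then H2O, SiO2
Reagents that add atoms: water, O
Why: Partial reduction of the nitrile by i-Bu2AlH stops at the N-aluminated aldimine, which is hydrolysed on work-up to the enal with the alkene geometry retained.

## Compound list

1 | propanal | CCC=O | starting material
2 | but-3-en-2-one (methyl vinyl ketone) | CC(=O)C=C | starting material
3 | (2R)-2-methyl-5-oxohexanal | CC(=O)CC[C@@H](C)C=O | intermediate
4 | (4R)-3-hydroxy-4-methylcyclohexan-1-one (aldol adduct, carbinol epimers, not isolated) | O=C1CC[C@@H](C)C(O)C1 | intermediate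
5 | (4R)-4-methylcyclohex-2-en-1-one | O=C1CC[C@@H](C)C=C1 | intermediate
6 | trimethyl{[(3S,4R)-3,4-dimethylcyclohex-1-en-1-yl]oxy}silane | C[Si](C)(C)OC=1CC[C@@H](C)[C@H](C)C=1 | intermediate
7 | (4R)-3,4-dimethylcyclohex-2-en-1-one | O=C1CC[C@@H](C)C(C)=C1 | intermediate
8 | trimethyl{[(4R)-3,3,4-trimethylcyclohex-1-en-1-yl]oxy}silane | C[Si](C)(C)OC=1CC[C@@H](C)C(C)(C)C=1 | intermediate
9 | (4R)-2-(hydroxymethyl)-3,3,4-trimethylcyclohexan-1-one (C-2 epimers) | O=C1CC[C@@H](C)C(C)(C)C1CO | intermediate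
10 | (2R,4R)-3,3,4-trimethyl-2-{[(1-phenyl-1H-tetrazol-5-yl)sulfanyl]methyl}cyclohexan-1-one | O=C1CC[C@@H](C)C(C)(C)[C@H]1CSc1nnnn1-c1ccccc1 | intermediate
11 | 1-phenyl-5-({[(1S,3R)-2,2,3-trimethyl-6-methylidenecyclohexyl]methyl}sulfanyl)-1H-tetrazole | C=C1CC[C@@H](C)C(C)(C)[C@H]1CSc1nnnn1-c1ccccc1 | intermediate
12 | 1-phenyl-5-({[(1S,3R)-2,2,3-trimethyl-6-methylidenecyclohexyl]methyl}sulfonyl)-1H-tetrazole | C=C1CC[C@@H](C)C(C)(C)[C@H]1CS(=O)(=O)c1nnnn1-c1ccccc1 | intermediate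
13 | 3-bromopropan-1-ol | OCCCBr | starting material
14 | (3-bromopropoxy)(tert-butyl)diphenylsilane | BrCCCO[Si](c1ccccc1)(c1ccccc1)C(C)(C)C | intermediate
15 | methyl 3-oxobutanoate | COC(=O)CC(C)=O | starting material
16 | (2S)-2-[(benzyloxy)methyl]oxirane | C(OCc1ccccc1)[C@@H]1CO1 | starting material
17 | lithium sodium dianion of methyl 3-oxobutanoate (not isolated) | [Li+].[Na+].COC(=O)[CH-]C(=O)[CH2-] | intermediate
18 | methyl (6S)-7-(benzyloxy)-6-hydroxy-3-oxoheptanoate | COC(=O)CC(=O)CC[C@H](O)COCc1ccccc1 | intermediate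
19 | methyl (6S)-7-(benzyloxy)-3-oxo-6-[(triethylsilyl)oxy]heptanoate | COC(=O)CC(=O)CC[C@H](O[Si](CC)(CC)CC)COCc1ccccc1 | intermediate
20 | methyl (6S)-7-hydroxy-3-oxo-6-[(triethylsilyl)oxy]heptanoate | COC(=O)CC(=O)CC[C@H](O[Si](CC)(CC)CC)CO | intermediate
21 | methyl (6S)-3,7-dioxo-6-[(triethylsilyl)oxy]heptanoate (not isolated) | COC(=O)CC(=O)CC[C@H](O[Si](CC)(CC)CC)C=O | intermediate
22 | methyl (3S)-2-hydroxy-6-oxo-3-[(triethylsilyl)oxy]cyclohexane-1-carboxylate (aldol adduct, mixture of epimers at the ester and carbinol carbons, not isolated) | COC(=O)C1C(O)[C@@H](O[Si](CC)(CC)CC)CCC1=O | intermediate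
23 | methyl (3S)-6-oxo-3-[(triethylsilyl)oxy]cyclohex-1-ene-1-carboxylate | COC(=O)C1=C[C@@H](O[Si](CC)(CC)CC)CCC1=O | intermediate
24 | {3-[(tert-butyldiphenylsilyl)oxy]propyl}magnesium bromide (not isolated) | Br[Mg]CCCO[Si](c1ccccc1)(c1ccccc1)C(C)(C)C | intermediate
25 | methyl (2S,3S)-2-{3-[(tert-butyldiphenylsilyl)oxy]propyl}-6-oxo-3-[(triethylsilyl)oxy]cyclohexane-1-carboxylate (epimers at the ester carbon and enol) | COC(=O)C1[C@H](CCCO[Si](c2ccccc2)(c2ccccc2)C(C)(C)C)[C@@H](O[Si](CC)(CC)CC)CCC1=O | intermediate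
26 | 3-bromoprop-1-ene | C=CCBr | starting material
27 | methyl (1R,2S,3S)-2-{3-[(tert-butyldiphenylsilyl)oxy]propyl}-6-oxo-1-(prop-2-en-1-yl)-3-[(triethylsilyl)oxy]cyclohexane-1-carboxylate | C=CC[C@@]1(C(=O)OC)[C@H](CCCO[Si](c2ccccc2)(c2ccccc2)C(C)(C)C)[C@@H](O[Si](CC)(CC)CC)CCC1=O | intermediate
28 | methyl (1R,2S,3S,6S)-2-{3-[(tert-butyldiphenylsilyl)oxy]propyl}-6-hydroxy-6-methyl-1-(prop-2-en-1-yl)-3-[(triethylsilyl)oxy]cyclohexane-1-carboxylate | C=CC[C@@]1(C(=O)OC)[C@H](CCCO[Si](c2ccccc2)(c2ccccc2)C(C)(C)C)[C@@H](O[Si](CC)(CC)CC)CC[C@]1(C)O | intermediate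
29 | (1S,2S,3S,4S)-3-{3-[(tert-butyldiphenylsilyl)oxy]propyl}-2-(hydroxymethyl)-1-methyl-2-(prop-2-en-1-yl)-4-[(triethylsilyl)oxy]cyclohexan-1-ol | C=CC[C@@]1(CO)[C@H](CCCO[Si](c2ccccc2)(c2ccccc2)C(C)(C)C)[C@@H](O[Si](CC)(CC)CC)CC[C@]1(C)O | intermediate
30 | (4aS,5S,6S,8aS)-2,2-di-tert-butyl-5-{3-[(tert-butyldiphenylsilyl)oxy]propyl}-8a-methyl-4a-(prop-2-en-1-yl)-6-[(triethylsilyl)oxy]hexahydro-4H-benzo[d][1,3,2]dioxasiline | C=CC[C@@]1(CO3)[C@H](CCCO[Si](c2ccccc2)(c2ccccc2)C(C)(C)C)[C@@H](O[Si](CC)(CC)CC)CC[C@]1(C)O[Si]3(C(C)(C)C)C(C)(C)C | intermediate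
31 | (4aS,5S,6S,8aS)-2,2-di-tert-butyl-5-{3-[(tert-butyldiphenylsilyl)oxy]propyl}-8a-methyl-4a-(prop-2-en-1-yl)hexahydro-4H-benzo[d][1,3,2]dioxasilin-6-ol | C=CC[C@@]1(CO3)[C@H](CCCO[Si](c2ccccc2)(c2ccccc2)C(C)(C)C)[C@@H](O)CC[C@]1(C)O[Si]3(C(C)(C)C)C(C)(C)C | intermediate
32 | (4aS,5S,8aS)-2,2-di-tert-butyl-5-{3-[(tert-butyldiphenylsilyl)oxy]propyl}-8a-methyl-4a-(prop-2-en-1-yl)tetrahydro-4H-benzo[d][1,3,2]dioxasilin-6(5H)-one | C=CC[C@@]1(CO3)[C@H](CCCO[Si](c2ccccc2)(c2ccccc2)C(C)(C)C)C(=O)CC[C@]1(C)O[Si]3(C(C)(C)C)C(C)(C)C | intermediate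
33 | diethyl (1-cyanoethyl)phosphonate | CCOP(=O)(OCC)C(C)C#N | starting material
34 | sodium salt of diethyl (1-cyanoethyl)phosphonate (not isolated) | [Na+].CCOP(=O)(OCC)[C-](C)C#N | intermediate
35 | (2Z)-2-[(4aS,5R,8aS)-2,2-di-tert-butyl-5-{3-[(tert-butyldiphenylsilyl)oxy]propyl}-8a-methyl-4a-(prop-2-en-1-yl)tetrahydro-4H-benzo[d][1,3,2]dioxasilin-6(5H)-ylidene]propanenitrile | C=CC[C@@]1(CO3)[C@H](CCCO[Si](c2ccccc2)(c2ccccc2)C(C)(C)C)/C(=C(/C)C#N)CC[C@]1(C)O[Si]3(C(C)(C)C)C(C)(C)C | intermediate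
36 | B-alkyl-9-borabicyclo[3.3.1]nonane adduct of 35 at the terminal carbon (not isolated) | C1CCC2CCCC1B2CCC[C@@]1(CO3)[C@H](CCCO[Si](c2ccccc2)(c2ccccc2)C(C)(C)C)/C(=C(/C)C#N)CC[C@]1(C)O[Si]3(C(C)(C)C)C(C)(C)C | intermediate
37 | (2Z)-2-[(4aS,5R,8aS)-2,2-di-tert-butyl-5-{3-[(tert-butyldiphenylsilyl)oxy]propyl}-4a-(3-hydroxypropyl)-8a-methyltetrahydro-4H-benzo[d][1,3,2]dioxasilin-6(5H)-ylidene]propanenitrile | OCCC[C@@]1(CO3)[C@H](CCCO[Si](c2ccccc2)(c2ccccc2)C(C)(C)C)/C(=C(/C)C#N)CC[C@]1(C)O[Si]3(C(C)(C)C)C(C)(C)C | intermediate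
38 | (2Z)-2-[(4aS,5R,8aS)-2,2-di-tert-butyl-5-{3-[(tert-butyldiphenylsilyl)oxy]propyl}-8a-methyl-4a-(3-oxopropyl)tetrahydro-4H-benzo[d][1,3,2]dioxasilin-6(5H)-ylidene]propanenitrile | O=CCC[C@@]1(CO3)[C@H](CCCO[Si](c2ccccc2)(c2ccccc2)C(C)(C)C)/C(=C(/C)C#N)CC[C@]1(C)O[Si]3(C(C)(C)C)C(C)(C)C | intermediate
39 | 2-(triphenyl-λ5-phosphanylidene)propanal | CC(C=O)=P(c1ccccc1)(c1ccccc1)c1ccccc1 | starting material
40 | (2Z)-2-[(4aS,5R,8aS)-2,2-di-tert-butyl-5-{3-[(tert-butyldiphenylsilyl)oxy]propyl}-8a-methyl-4a-[(3E)-4-methyl-5-oxopent-3-en-1-yl]tetrahydro-4H-benzo[d][1,3,2]dioxasilin-6(5H)-ylidene]propanenitrile | O=C/C(C)=C/CC[C@@]1(CO3)[C@H](CCCO[Si](c2ccccc2)(c2ccccc2)C(C)(C)C)/C(=C(/C)C#N)CC[C@]1(C)O[Si]3(C(C)(C)C)C(C)(C)C | intermediate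
41 | potassium salt of sulfone 12 deprotonated at the methylene carbon next to sulfur (not isolated) | [K+].C=C1CC[C@@H](C)C(C)(C)[C@H]1[CH-]S(=O)(=O)c1nnnn1-c1ccccc1 | intermediate
42 | (2Z)-2-[(4aS,5R,8aS)-2,2-di-tert-butyl-5-{3-[(tert-butyldiphenylsilyl)oxy]propyl}-8a-methyl-4a-{(3E,5E)-4-methyl-6-[(1S,3R)-2,2,3-trimethyl-6-methylidenecyclohexyl]hexa-3,5-dien-1-yl}tetrahydro-4H-benzo[d][1,3,2]dioxasilin-6(5H)-ylidene]propanenitrile | C=C1CC[C@@H](C)C(C)(C)[C@H]1/C=C/C(C)=C/CC[C@@]1(CO3)[C@H](CCCO[Si](c2ccccc2)(c2ccccc2)C(C)(C)C)/C(=C(/C)C#N)CC[C@]1(C)O[Si]3(C(C)(C)C)C(C)(C)C | intermediate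
43 | (2Z)-2-[(2R,3S,4S)-4-hydroxy-3-(hydroxymethyl)-2-(3-hydroxypropyl)-4-methyl-3-{(3E,5E)-4-methyl-6-[(1S,3R)-2,2,3-trimethyl-6-methylidenecyclohexyl]hexa-3,5-dien-1-yl}cyclohexylidene]propanenitrile | C=C1CC[C@@H](C)C(C)(C)[C@H]1/C=C/C(C)=C/CC[C@@]1(CO)[C@H](CCCO)/C(=C(/C)C#N)CC[C@]1(C)O | intermediate
44 | aldimine of 45 (C=NH in place of C=O; N-aluminated in the flask, drawn as the free imine, not isolated) | C=C1CC[C@@H](C)C(C)(C)[C@H]1/C=C/C(C)=C/CC[C@@]1(CO)[C@H](CCCO)/C(=C(/C)C=N)CC[C@]1(C)O | intermediate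
45 | (2Z)-2-[(2R,3S,4S)-4-hydroxy-3-(hydroxymethyl)-2-(3-hydroxypropyl)-4-methyl-3-{(3E,5E)-4-methyl-6-[(1S,3R)-2,2,3-trimethyl-6-methylidenecyclohexyl]hexa-3,5-dien-1-yl}cyclohexylidene]propanal | C=C1CC[C@@H](C)C(C)(C)[C@H]1/C=C/C(C)=C/CC[C@@]1(CO)[C@H](CCCO)/C(=C(/C)C=O)CC[C@]1(C)O | target

## Totals and risks

Total step count: 28 (fragment A steps 1–9, side chain reagent step 10, fragment B steps 11–25, coupling and end game steps 26–28).

Longest linear sequence: 18 steps (steps 11–28, from 15 and 16 to 45), which is 64 % of the total.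

The three steps most likely to fail:

**Step 14 (ring B closure).** The α-silyloxy aldehyde 21 can epimerise, and the alkylidene keto ester 23 can lose silanol and aromatise to a salicylate. The fallback sets out from 20 and comes back at 25, closing ring B by an intramolecular Michael addition instead. Alcohol 20 is oxidised as before, and the crude aldehyde is treated with Ph3P=CHCHO to give the enal methyl (6S,7E)-3,9-dioxo-6-[(triethylsilyl)oxy]non-7-enoate F1. Catalytic K2CO3 in MeCN at 0 °C then closes ring B by a 6-exo Michael addition of the β-keto ester carbon onto the enal. Under thermodynamic control the new chain sits trans to the silyloxy group, giving methyl (2S,3S)-6-oxo-2-(2-oxoethyl)-3-[(triethylsilyl)oxy]cyclohexane-1-carboxylate F2. Methylenation of the aldehyde with Ph3P=CH2 (2.2 equiv, the β-keto ester being masked as its enolate) gives methyl (2S,3S)-6-oxo-2-(prop-2-en-1-yl)-3-[(triethylsilyl)oxy]cyclohexane-1-carboxylate F3. Hydroboration–oxidation (9-BBN-H, then H2O2, NaOAc) gives methyl (2S,3S)-2-(3-hydroxypropyl)-6-oxo-3-[(triethylsilyl)oxy]cyclohexane-1-carboxylate F4, and silylation with t-BuPh2SiCl and imidazole returns to 25.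

**Step 17 (methyl addition at the carbinol carbon).** The facial selectivity rests on a conformational argument, and the tertiary alkoxide next to the ester can undergo retro-aldol cleavage. The fallback sets out from 27 and comes back at 29, using a hydroxyl-directed epoxidation instead of a carbonyl addition. Methylenation of the ketone of 27 (Zn, CH2Br2, TiCl4) gives methyl (1R,2S,3S)-2-{3-[(tert-butyldiphenylsilyl)oxy]propyl}-6-methylidene-1-(prop-2-en-1-yl)-3-[(triethylsilyl)oxy]cyclohexane-1-carboxylate F5. Reduction with i-Bu2AlH gives [(1R,2S,3S)-2-{3-[(tert-butyldiphenylsilyl)oxy]propyl}-6-methylidene-1-(prop-2-en-1-yl)-3-[(triethylsilyl)oxy]cyclohexyl]methanol F6. VO(acac)2 and t-BuOOH deliver oxygen to the 1,1-disubstituted alkene from the face of the hydroxymethyl group, giving [(3S,4S,5S,6S)-5-{3-[(tert-butyldiphenylsilyl)oxy]propyl}-4-(prop-2-en-1-yl)-6-[(triethylsilyl)oxy]-1-oxaspiro[2.5]octan-4-yl]methanol F7. LiAlH4 opens the epoxide at its unsubstituted carbon and gives diol 29 with the tertiary hydroxyl cis to the hydroxymethyl group.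

**Step 22 (tetrasubstituted Z-alkene).** The ketone is hindered and the Z/E ratio of the olefination is uncertain. The fallback sets out from 32 and comes back at 35, replacing the olefination by an addition and oxidative transposition. CH2=C(CH3)MgBr with CeCl3 adds to 32 to give (4aS,5S,8aS)-2,2-di-tert-butyl-5-{3-[(tert-butyldiphenylsilyl)oxy]propyl}-8a-methyl-4a-(prop-2-en-1-yl)-6-(prop-1-en-2-yl)hexahydro-4H-benzo[d][1,3,2]dioxasilin-6-ol F8 as a mixture of carbinol epimers. Babler–Dauben oxidative 1,3-transposition with pyridinium chlorochromate, [C5H5NH][CrO3Cl], gives the enal, which is equilibrated with catalytic iodine under light toward the less strained isomer (2Z)-2-[(4aS,5R,8aS)-2,2-di-tert-butyl-5-{3-[(tert-butyldiphenylsilyl)oxy]propyl}-8a-methyl-4a-(prop-2-en-1-yl)tetrahydro-4H-benzo[d][1,3,2]dioxasilin-6(5H)-ylidene]propanal F9, the two isomers being separated. NH2OH·HCl and pyridine give (2Z)-2-[(4aS,5R,8aS)-2,2-di-tert-butyl-5-{3-[(tert-butyldiphenylsilyl)oxy]propyl}-8a-methyl-4a-(prop-2-en-1-yl)tetrahydro-4H-benzo[d][1,3,2]dioxasilin-6(5H)-ylidene]propanal oxime F10, and dehydration with Ac2O at 80 °C returns to nitrile 35.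

## Further compounds

F1 | step 14 | methyl (6S,7E)-3,9-dioxo-6-[(triethylsilyl)oxy]non-7-enoate | COC(=O)CC(=O)CC[C@H](O[Si](CC)(CC)CC)/C=C/C=O
F2 | step 14 | methyl (2S,3S)-6-oxo-2-(2-oxoethyl)-3-[(triethylsilyl)oxy]cyclohexane-1-carboxylate | COC(=O)C1[C@H](CC=O)[C@@H](O[Si](CC)(CC)CC)CCC1=O
F3 | step 14 | methyl (2S,3S)-6-oxo-2-(prop-2-en-1-yl)-3-[(triethylsilyl)oxy]cyclohexane-1-carboxylate | COC(=O)C1[C@H](CC=C)[C@@H](O[Si](CC)(CC)CC)CCC1=O
F4 | step 14 | methyl (2S,3S)-2-(3-hydroxypropyl)-6-oxo-3-[(triethylsilyl)oxy]cyclohexane-1-carboxylate | COC(=O)C1[C@H](CCCO)[C@@H](O[Si](CC)(CC)CC)CCC1=O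
F5 | step 17 | methyl (1R,2S,3S)-2-{3-[(tert-butyldiphenylsilyl)oxy]propyl}-6-methylidene-1-(prop-2-en-1-yl)-3-[(triethylsilyl)oxy]cyclohexane-1-carboxylate | C=CC[C@@]1(C(=O)OC)[C@H](CCCO[Si](c2ccccc2)(c2ccccc2)C(C)(C)C)[C@@H](O[Si](CC)(CC)CC)CCC1=C
F6 | step 17 | [(1R,2S,3S)-2-{3-[(tert-butyldiphenylsilyl)oxy]propyl}-6-methylidene-1-(prop-2-en-1-yl)-3-[(triethylsilyl)oxy]cyclohexyl]methanol | C=CC[C@@]1(CO)[C@H](CCCO[Si](c2ccccc2)(c2ccccc2)C(C)(C)C)[C@@H](O[Si](CC)(CC)CC)CCC1=C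
F7 | step 17 | [(3S,4S,5S,6S)-5-{3-[(tert-butyldiphenylsilyl)oxy]propyl}-4-(prop-2-en-1-yl)-6-[(triethylsilyl)oxy]-1-oxaspiro[2.5]octan-4-yl]methanol | C=CC[C@@]1(CO)[C@H](CCCO[Si](c2ccccc2)(c2ccccc2)C(C)(C)C)[C@@H](O[Si](CC)(CC)CC)CC[C@@]12CO2
F8 | step 22 | (4aS,5S,8aS)-2,2-di-tert-butyl-5-{3-[(tert-butyldiphenylsilyl)oxy]propyl}-8a-methyl-4a-(prop-2-en-1-yl)-6-(prop-1-en-2-yl)hexahydro-4H-benzo[d][1,3,2]dioxasilin-6-ol (carbinol epimers) | C=CC[C@@]1(CO3)[C@H](CCCO[Si](c2ccccc2)(c2ccccc2)C(C)(C)C)C(O)(C(C)=C)CC[C@]1(C)O[Si]3(C(C)(C)C)C(C)(C)C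
F9 | step 22 | (2Z)-2-[(4aS,5R,8aS)-2,2-di-tert-butyl-5-{3-[(tert-butyldiphenylsilyl)oxy]propyl}-8a-methyl-4a-(prop-2-en-1-yl)tetrahydro-4H-benzo[d][1,3,2]dioxasilin-6(5H)-ylidene]propanal | C=CC[C@@]1(CO3)[C@H](CCCO[Si](c2ccccc2)(c2ccccc2)C(C)(C)C)/C(=C(/C)C=O)CC[C@]1(C)O[Si]3(C(C)(C)C)C(C)(C)C
F10 | step 22 | (2Z)-2-[(4aS,5R,8aS)-2,2-di-tert-butyl-5-{3-[(tert-butyldiphenylsilyl)oxy]propyl}-8a-methyl-4a-(prop-2-en-1-yl)tetrahydro-4H-benzo[d][1,3,2]dioxasilin-6(5H)-ylidene]propanal oxime | C=CC[C@@]1(CO3)[C@H](CCCO[Si](c2ccccc2)(c2ccccc2)C(C)(C)C)/C(=C(/C)C=NO)CC[C@]1(C)O[Si]3(C(C)(C)C)C(C)(C)C
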